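**Retrosynthetic overview**
1. Target ⇐ late 8α,9α‑epoxidation and deprotection ⇐ 6α‑aroyloxy‑7β‑ol ⇐ 6α‑hydroxy‑7‑enone ⇐ 6,7‑dione ⇐ trans‑fused 4β‑hydroxy‑dauc‑8‑en‑6‑one.
2. That β‑hydroxy ketone ⇐ iPr addition to the C4 ketone and Tamao–Fleming oxidation of a C6 vinylsilane in a bicyclic dienone.
3. Key step: the five‑ and seven‑membered rings form together (C1–C5 and C6–C7) by Rh(I) [5+2] cycloaddition of a silyl ynone tethered through the cyclopropane to a vinylcyclopropane; the C1 quaternary centre is carried over from the cyclopropane.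
4. Vinylcyclopropane–ynone ⇐ nerol: Charette cyclopropanation (sets C1), CH2OH → isopropenyl, prenyl → methyl ester → ynone.
5. Ring order: sacrificial cyclopropane → 5‑ and 7‑rings in one operation → epoxide last.

Assumption: daucane numbering is used for bicyclic compounds (C1 = quaternary ring‑fusion C bearing Me‑15, C2/C3 = CH2, C4 = C(OH)iPr, C5 = ring‑fusion CH, C6–C10 = seven‑ring, Me‑14 on C8); the target is (1R,4R,5S,6R,7S,8R,9S) = 1β‑Me, 4β‑OH, 5α‑H, 6α‑O‑aroyl, 7β‑OH, 8α,9α‑epoxide.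

**Step 1**
Reactants: 1 nerol, (2Z)-3,7-dimethylocta-2,6-dien-1-ol
Product: 2 [(1S,2R)-2-methyl-2-(4-methylpent-3-en-1-yl)cyclopropyl]methanol
Conditions: Et2Zn, CH2I2, DME; (4R,5R)-2-butyl-N,N,N',N'-tetramethyl-1,3,2-dioxaborolane-4,5-dicarboxamide (1.2 equiv), CH2Cl2, −10 °C → rt
Reagents that add atoms: diiodomethane, ICI
Why: Charette asymmetric Simmons–Smith cyclopropanation reacts only at the allylic‑alcohol alkene, the Z‑alkene fixes the chain cis to CH2OH, and the (R,R)‑ligand delivers CH2 to the face that gives the (1S,2R) product (same facial sense as cinnamyl alcohol → (1S,2S)), which sets the future C1.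

**Step 2**
Reactants: 2 [(1S,2R)-2-methyl-2-(4-methylpent-3-en-1-yl)cyclopropyl]methanol
Product: 3 (1S,2R)-2-methyl-2-(4-methylpent-3-en-1-yl)cyclopropane-1-carboxylic acid
Conditions: TEMPO (10 mol %), PhI(OAc)2 (2.2 equiv), MeCN/H2O 1:1, rt
Reagents that add atoms: water, O
Why: TEMPO/PhI(OAc)2 oxidation of a primary alcohol through the aldehyde hydrate to the acid leaves the trisubstituted alkene and the cyclopropane untouched.

**Step 3**
Reactants: 3 (1S,2R)-2-methyl-2-(4-methylpent-3-en-1-yl)cyclopropane-1-carboxylic acid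
Product: 4 1-[(1S,2R)-2-methyl-2-(4-methylpent-3-en-1-yl)cyclopropyl]ethan-1-one
Conditions: MeLi (2.3 equiv), Et2O, 0 °C → rt; inverse quench into aq. NH4Cl
Reagents that add atoms: methyllithium, [Li]C
Why: Methyllithium adds to the lithium carboxylate to give a stable dilithium gem‑diolate that releases the methyl ketone only on work‑up, and the cyclopropyl α‑CH does not epimerise.

**Step 4**
Reactants: 4 1-[(1S,2R)-2-methyl-2-(4-methylpent-3-en-1-yl)cyclopropyl]ethan-1-one
Product: 6 methyl 3-[(1R,2S)-2-acetyl-1-methylcyclopropyl]propanoate, via keto aldehyde 5 (not isolated)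
Conditions: O3, NaOH (2.5 M in MeOH), CH2Cl2, −78 °C
Reagents that add atoms: ozone, [O-][O+]=O; methanol, CO
Why: Marshall ozonolysis cleaves the only alkene, and the aldehyde is oxidised in situ by ozone as its methyl hemiacetal to the methyl ester, with acetone lost.

**Step 5**
Reactants: 6 methyl 3-[(1R,2S)-2-acetyl-1-methylcyclopropyl]propanoate
Product: 7 methyl 3-[(1R,2R)-1-methyl-2-(prop-1-en-2-yl)cyclopropyl]propanoate
Conditions: Ph3PCH3Br, NaHMDS, THF, 0 °C → rt
Reagents that add atoms: methyltriphenylphosphonium bromide, C[P+](c1ccccc1)(c1ccccc1)c1ccccc1.[Br-]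
Why: Wittig methylenation of the methyl ketone gives the isopropenyl (vinylcyclopropane) unit while the methyl ester is inert to the non‑stabilised ylide at this temperature.

**Step 6**
Reactants: 8 benzyl(chloro)dimethylsilane; 9 ethynylmagnesium bromide
Product: 10 benzyl(ethynyl)dimethylsilane
Conditions: THF, 0 °C → rt
Reagents that add atoms: none
Why: Nucleophilic substitution at silicon by the acetylide Grignard gives the alkynylsilane that carries an oxidisable benzyldimethylsilyl group.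

**Step 7**
Reactants: 7 methyl 3-[(1R,2R)-1-methyl-2-(prop-1-en-2-yl)cyclopropyl]propanoate; 10 benzyl(ethynyl)dimethylsilane
Product: 12 1-[benzyl(dimethyl)silyl]-5-[(1R,2R)-1-methyl-2-(prop-1-en-2-yl)cyclopropyl]pent-1-yn-3-one, via lithium acetylide 11 (not isolated)
Conditions: 10, n-BuLi, THF, −78 °C; BF3·OEt2; then 7, −78 °C
Reagents that add atoms: none
Why: BF3‑mediated acylation of a lithium acetylide by an ester (Yamaguchi conditions) stops at the ynone because the tetrahedral borate adduct survives until work‑up.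

**Step 8**
Reactants: 12 1-[benzyl(dimethyl)silyl]-5-[(1R,2R)-1-methyl-2-(prop-1-en-2-yl)cyclopropyl]pent-1-yn-3-one
Product: 13 (3aR)-8-[benzyl(dimethyl)silyl]-3a,6-dimethyl-3,3a,4,7-tetrahydroazulen-1(2H)-one (daucane numbering: 4‑oxo, Δ5, Δ8, 6‑silyl, without the isopropyl group)
Conditions: [Rh(CO)2Cl]2 (5 mol %), 1,2-dichloroethane (0.02 M), 60 °C
Reagents that add atoms: none
Why: Proposed new method: Rh(I) binds the isopropenyl group and the cis‑tethered alkyne, strain‑driven insertion into the C1–C9 cyclopropane bond (the only cleavage the three‑atom tether can follow) gives a σ,π‑allyl rhodacycle, and alkyne insertion plus reductive elimination form C6–C7 and C1–C5, so both carbocycles and the C8=C9 alkene arise in one operation while C1 keeps its configuration because the C1–Rh bond forms and is replaced with retention; the closest known reactions are the Wender Rh‑catalysed vinylcyclopropane–alkyne [5+2] cycloaddition and the [5+2] of cis‑2‑ene‑vinylcyclopropanes tethered through the cyclopropane.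

**Step 9**
Reactants: 13 (3aR)-8-[benzyl(dimethyl)silyl]-3a,6-dimethyl-3,3a,4,7-tetrahydroazulen-1(2H)-one
Product: 14 (1R,4R)-6-[benzyl(dimethyl)silyl]dauca-5,8-dien-4β-ol
Conditions: iPrMgCl, LaCl3·2LiCl, THF, 0 °C
Reagents that add atoms: isopropylmagnesium chloride, CC(C)[Mg]Cl
Why: Lanthanum‑promoted 1,2‑addition of the Grignard reagent suppresses enolisation and β‑hydride reduction, and attack anti to the pseudo‑axial C1 methyl group (α‑face) gives the 4β‑OH (4R) tertiary alcohol.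

**Step 10**
Reactants: 14 (1R,4R)-6-[benzyl(dimethyl)silyl]dauca-5,8-dien-4β-ol
Product: 16 (1R,4R,5R)-4β-hydroxy-5α-dauc-8-en-6-one, via cyclic siloxane 15 (not isolated)
Conditions: TBAF, THF, 0 °C; then KHCO3, 30% H2O2, MeOH, rt
Reagents that add atoms: hydrogen peroxide, OO
Why: Tamao–Fleming oxidation of a γ‑hydroxy vinyl‑benzyldimethylsilane (the Trost aldol‑surrogate protocol) turns C6–Si into the C6 enol and then the ketone, and C5 settles as the trans‑fused 5α‑H epimer in which C6 is trans to the isopropyl group and hydrogen‑bonded to the 4‑OH.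

**Step 11**
Reactants: 16 (1R,4R,5R)-4β-hydroxy-5α-dauc-8-en-6-one
Product: 17 (1R,4R,5R)-4β-hydroxy-5α-dauc-8-ene-6,7-dione
Conditions: SeO2 (1.2 equiv), 1,4-dioxane/H2O 20:1, 70 °C
Reagents that add atoms: selenium dioxide, O=[Se]=O
Why: Riley oxidation proceeds through the conjugated C6/C7 enol, so the doubly activated (α‑keto and allylic) C7 methylene is oxidised to the carbonyl in preference to the hindered C5 methine.

**Step 12**
Reactants: 17 (1R,4R,5R)-4β-hydroxy-5α-dauc-8-ene-6,7-dione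
Product: 18 (1R,4R,5S,6R)-4β,6α-dihydroxy-5α-dauc-8-en-7-one
Conditions: Me4NBH(OAc)3 (1.3 equiv), MeCN/AcOH 1:1, −35 °C
Reagents that add atoms: none
Why: Evans–Saksena hydroxyl‑directed reduction delivers hydride from the boron bound to the 4β‑OH through a six‑membered transition state onto the β‑face of the C6 carbonyl only, giving the 6α‑OH, while the C7 enone carbonyl has no directing hydroxyl at the outset.

**Step 13**
Reactants: 18 (1R,4R,5S,6R)-4β,6α-dihydroxy-5α-dauc-8-en-7-one; 19 4-acetoxybenzoyl chloride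
Product: 20 (1R,4R,5S,6R)-6α-(4-acetoxybenzoyloxy)-4β-hydroxy-5α-dauc-8-en-7-one
Conditions: pyridine, DMAP (cat.), CH2Cl2, 0 °C → rt
Reagents that add atoms: none
Why: DMAP‑catalysed acylation hits the only secondary hydroxyl (C6) because the tertiary 4‑OH is unreactive and C7 is still a ketone, so no diol differentiation is needed.

**Step 14**
Reactants: 20 (1R,4R,5S,6R)-6α-(4-acetoxybenzoyloxy)-4β-hydroxy-5α-dauc-8-en-7-one
Product: 21 (1R,4R,5S,6R,7R)-6α-(4-acetoxybenzoyloxy)-5α-dauc-8-ene-4β,7β-diol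
Conditions: NaBH4, CeCl3·7H2O, MeOH, −78 °C
Reagents that add atoms: none
Why: Luche 1,2‑reduction of the enone takes hydride on the α‑face (axial attack anti to the pseudo‑axial C6–H, with the β‑face screened by the axial C1 methyl and the pseudo‑equatorial ester not interfering), giving the equatorial 7β‑OH trans to the 6α‑ester.

**Step 15**
Reactants: 21 (1R,4R,5S,6R,7R)-6α-(4-acetoxybenzoyloxy)-5α-dauc-8-ene-4β,7β-diol
Product: 23 (1R,4R,5S,6R,7S,8S,9S)-6α-(4-acetoxybenzoyloxy)-8α,9α-epoxy-7β-(trimethylsilyloxy)-5α-daucan-4β-ol, via silyl ether 22 (not isolated)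
Conditions: BSA (1.5 equiv), CH2Cl2, rt; then mCPBA, NaHCO3, 0 °C
Reagents that add atoms: N,O-bis(trimethylsilyl)acetamide, CC(=N[Si](C)(C)C)O[Si](C)(C)C; meta-chloroperoxybenzoic acid, OOC(=O)c1cccc(Cl)c1
Why: Transient silylation of the 7β‑OH switches off hydroxyl‑directed (Henbest) delivery, so the Prilezhaev epoxidation of the trisubstituted alkene is sterically controlled and occurs on the α‑face, anti to the axial C1 methyl (1,3 to C9) and to the 7β‑siloxy group.

**Step 16**
Reactants: 23 (1R,4R,5S,6R,7S,8S,9S)-6α-(4-acetoxybenzoyloxy)-8α,9α-epoxy-7β-(trimethylsilyloxy)-5α-daucan-4β-ol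
Product: 24 (1R,4R,5S,6R,7S,8R,9S)-8α,9α-epoxy-4β,7β-dihydroxy-5α-daucan-6α-yl 4-hydroxybenzoate (CNP0290052.1)
Conditions: K2CO3 (0.3 equiv), MeOH, 0 °C, 20 min; AcOH quench
Reagents that add atoms: none
Why: Mild methanolysis removes the phenolic acetate first and then the trimethylsilyl ether, and the resulting phenoxide deactivates the benzoate towards methanolysis or acyl migration while the short cold exposure avoids Payne rearrangement.

**Compound list**
1 | nerol, (2Z)-3,7-dimethylocta-2,6-dien-1-ol | CC(C)=CCC/C(C)=C\CO | starting material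
2 | [(1S,2R)-2-methyl-2-(4-methylpent-3-en-1-yl)cyclopropyl]methanol | CC(C)=CCC[C@]1(C)C[C@@H]1CO | intermediate
3 | (1S,2R)-2-methyl-2-(4-methylpent-3-en-1-yl)cyclopropane-1-carboxylic acid | CC(C)=CCC[C@]1(C)C[C@@H]1C(=O)O | intermediate
4 | 1-[(1S,2R)-2-methyl-2-(4-methylpent-3-en-1-yl)cyclopropyl]ethan-1-one | CC(C)=CCC[C@]1(C)C[C@@H]1C(C)=O | intermediate
5 | 3-[(1R,2S)-2-acetyl-1-methylcyclopropyl]propanal | O=CCC[C@]1(C)C[C@@H]1C(C)=O | intermediate (not isolated)
6 | methyl 3-[(1R,2S)-2-acetyl-1-methylcyclopropyl]propanoate | COC(=O)CC[C@]1(C)C[C@@H]1C(C)=O | intermediate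
7 | methyl 3-[(1R,2R)-1-methyl-2-(prop-1-en-2-yl)cyclopropyl]propanoate | COC(=O)CC[C@]1(C)C[C@@H]1C(C)=C | intermediate
8 | benzyl(chloro)dimethylsilane | C[Si](C)(Cl)Cc1ccccc1 | starting material
9 | ethynylmagnesium bromide | C#C[Mg]Br | starting material
10 | benzyl(ethynyl)dimethylsilane | C#C[Si](C)(C)Cc1ccccc1 | intermediate
11 | lithium [benzyl(dimethyl)silyl]acetylide | [Li]C#C[Si](C)(C)Cc1ccccc1 | intermediate (not isolated)
12 | 1-[benzyl(dimethyl)silyl]-5-[(1R,2R)-1-methyl-2-(prop-1-en-2-yl)cyclopropyl]pent-1-yn-3-one | C[Si](C)(Cc1ccccc1)C#CC(=O)CC[C@]1(C)C[C@@H]1C(C)=C | intermediate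
13 | (3aR)-8-[benzyl(dimethyl)silyl]-3a,6-dimethyl-3,3a,4,7-tetrahydroazulen-1(2H)-one | O=C1CC[C@]2(C)CC=C(C)CC([Si](C)(C)Cc3ccccc3)=C12 | intermediate
14 | (1R,4R)-6-[benzyl(dimethyl)silyl]dauca-5,8-dien-4β-ol | CC(C)[C@]1(O)CC[C@]2(C)CC=C(C)CC([Si](C)(C)Cc3ccccc3)=C12 | intermediate
15 | cyclic siloxane of 14 (O4–SiMe2–C6 1,2-oxasilole, benzyl lost) | CC(C)[C@]1(O4)CC[C@]2(C)CC=C(C)CC([Si]4(C)C)=C12 | intermediate (not isolated)
16 | (1R,4R,5R)-4β-hydroxy-5α-dauc-8-en-6-one | CC(C)[C@]1(O)CC[C@]2(C)CC=C(C)CC(=O)[C@H]21 | intermediate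
17 | (1R,4R,5R)-4β-hydroxy-5α-dauc-8-ene-6,7-dione | CC(C)[C@]1(O)CC[C@]2(C)CC=C(C)C(=O)C(=O)[C@H]21 | intermediate
18 | (1R,4R,5S,6R)-4β,6α-dihydroxy-5α-dauc-8-en-7-one | CC(C)[C@]1(O)CC[C@]2(C)CC=C(C)C(=O)[C@H](O)[C@H]21 | intermediate
19 | 4-acetoxybenzoyl chloride | CC(=O)Oc1ccc(cc1)C(Cl)=O | starting material
20 | (1R,4R,5S,6R)-6α-(4-acetoxybenzoyloxy)-4β-hydroxy-5α-dauc-8-en-7-one | CC(C)[C@]1(O)CC[C@]2(C)CC=C(C)C(=O)[C@H](OC(=O)c3ccc(OC(C)=O)cc3)[C@H]21 | intermediate
21 | (1R,4R,5S,6R,7R)-6α-(4-acetoxybenzoyloxy)-5α-dauc-8-ene-4β,7β-diol | CC(C)[C@]1(O)CC[C@]2(C)CC=C(C)[C@@H](O)[C@H](OC(=O)c3ccc(OC(C)=O)cc3)[C@H]21 | intermediate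
22 | 7-O-trimethylsilyl ether of 21 | CC(C)[C@]1(O)CC[C@]2(C)CC=C(C)[C@@H](O[Si](C)(C)C)[C@H](OC(=O)c3ccc(OC(C)=O)cc3)[C@H]21 | intermediate (not isolated)
23 | (1R,4R,5S,6R,7S,8S,9S)-6α-(4-acetoxybenzoyloxy)-8α,9α-epoxy-7β-(trimethylsilyloxy)-5α-daucan-4β-ol | CC(C)[C@]1(O)CC[C@]2(C)C[C@@H]3O[C@]3(C)[C@@H](O[Si](C)(C)C)[C@H](OC(=O)c3ccc(OC(C)=O)cc3)[C@H]21 | intermediate
24 | (1R,4R,5S,6R,7S,8R,9S)-8α,9α-epoxy-4β,7β-dihydroxy-5α-daucan-6α-yl 4-hydroxybenzoate | CC(C)[C@]1(O)CC[C@]2(C)C[C@@H]3O[C@]3(C)[C@@H](O)[C@H](OC(=O)c3ccc(O)cc3)[C@H]21 | target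

**Step count**
Total: 16 steps. Longest linear sequence: 15 steps (steps 1–5 and 7–16, from nerol); step 6 is a one‑step side branch.

**Three steps most likely to fail**

Step 8. The [5+2] has to break the cyclopropane at a quaternary carbon and form a quaternary centre by reductive elimination; a [3+2] pathway (bond to C9 instead of C7) or no C–C activation are the likely failures. The fallback sets out from 7 and returns at 16. It swaps the 2π partner for an alkene, for which the [5+2] of cis‑ene‑vinylcyclopropanes tethered through the cyclopropane is precedented, and brings in the C5=C6 unsaturation and the C6 oxygen afterwards. MeNH(OMe)·HCl/iPrMgCl converts 7 into Weinreb amide F1, and vinylmagnesium bromide gives vinyl ketone F2. [Rh(CO)2Cl]2 (toluene, 80 °C) then gives bicyclic ketone F3, whose C5 configuration does not matter. TMSOTf/Et3N gives the more substituted silyl enol ether F4, and Pd(OAc)2 (Saegusa–Ito) gives enone F5. CuCl/NaOtBu/B2pin2/MeOH adds boron to C6 from the α‑face with α‑protonation at C5 to give boronate F6, which NaBO3 oxidises to hydroxy ketone F7. iPrMgCl/LaCl3·2LiCl gives diol F8, and Dess–Martin oxidation of its secondary alcohol gives 16.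

Step 11. Hot, weakly acidic SeO2 may dehydrate the tertiary aldol or over‑oxidise allylic positions. The fallback sets out from 16 and returns at 17, using enolate chemistry instead. LDA (2.2 equiv, THF, −78 °C) forms the alkoxide/C7 dienolate, and 2‑(phenylsulfonyl)‑3‑phenyloxaziridine hydroxylates it at C7 to give α‑ketol F9 (either C7 epimer is acceptable). Dess–Martin periodinane then oxidises F9 to dione 17.

Step 12. The ene‑1,2‑dione may be partly enolised, or the new 6‑OH may direct further reduction of C7. The fallback sets out from 17 and returns at 18 by over‑reducing on purpose and re‑oxidising selectively. Excess Me4NBH(OAc)3 (−20 → 0 °C) gives triol F10, with C6 set by delivery from the 4‑OH and C7 by delivery from the new 6α‑OH. MnO2 (CH2Cl2, rt) then oxidises only the allylic 7‑OH, giving 18.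

**Further compounds**
F1 | step 8 | N-methoxy-N-methyl-3-[(1R,2R)-1-methyl-2-(prop-1-en-2-yl)cyclopropyl]propanamide | CON(C)C(=O)CC[C@]1(C)C[C@@H]1C(C)=C
F2 | step 8 | 5-[(1R,2R)-1-methyl-2-(prop-1-en-2-yl)cyclopropyl]pent-1-en-3-one | C=CC(=O)CC[C@]1(C)C[C@@H]1C(C)=C
F3 | step 8 | (3aR)-3a,6-dimethyl-3,3a,4,7,8,8a-hexahydroazulen-1(2H)-one | O=C1CC[C@]2(C)CC=C(C)CCC12
F4 | step 8 | (3aR)-3a,6-dimethyl-1-(trimethylsilyloxy)-2,3,3a,4,7,8-hexahydroazulene | C[Si](C)(C)OC=1CC[C@]2(C)CC=C(C)CCC2=1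
F5 | step 8 | (3aR)-3a,6-dimethyl-3,3a,4,7-tetrahydroazulen-1(2H)-one | O=C1CC[C@]2(C)CC=C(C)CC=C12
F6 | step 8 | 6α-(pinacolboryl)-5α-H bicyclic ketone (boron on C6 of F5) | O=C1CC[C@]2(C)CC=C(C)C[C@H](B3OC(C)(C)C(C)(C)O3)[C@H]21
F7 | step 8 | 6α-hydroxy-5α-H bicyclic ketone (C4 ketone, no isopropyl) | O=C1CC[C@]2(C)CC=C(C)C[C@H](O)[C@H]21
F8 | step 8 | 5α-dauc-8-ene-4β,6α-diol | CC(C)[C@]1(O)CC[C@]2(C)CC=C(C)C[C@H](O)[C@H]21
F9 | step 11 | 4β,7-dihydroxy-5α-dauc-8-en-6-one (C7 epimers) | CC(C)[C@]1(O)CC[C@]2(C)CC=C(C)C(O)C(=O)[C@H]21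
F10 | step 12 | 5α-dauc-8-ene-4β,6α,7β-triol | CC(C)[C@]1(O)CC[C@]2(C)CC=C(C)[C@@H](O)[C@H](O)[C@H]21
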